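| flask | substrate | partner | other conformer | remark | time |
|---|---|---|---|---|---|
| Tuesday's | 0.066 M | 2 equiv | 0.50 equiv | run made earlier |  |
| alpha | 0.060 M | 2.00 equiv | 0.500 equiv |  | 6.0 min |
| epsilon | 0.25 M | 1.30 equiv | 0.120 equiv |  | 6.0 min |
| delta | 0.030 M | 1.30 equiv | 2.00 equiv |  | 6.0 min |
| zeta | 0.060 M | 2.00 equiv | 1.00 equiv |  | 6.0 min |
| eta | 0.060 M | 1.00 equiv | 0.500 equiv |  | 6.0 min |

Tuesday's run (percent of the substrate and other conformer together charged)

| time / s | target / % | substrate / % |
|---|---|---|
| 12.0 | 23.6 | 41.6 |
| 25.0 | 33.7 | 29.4 |
| 40.0 | 41.8 | 19.3 |
| 50.0 | 41.5 | 15.4 |
| 60.0 | 47.1 | 13.3 |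
| 80.0 | 49.0 | 6.0 |

(readings scatter by 1 percentage point)

- percent here means substrate units held: one side product counts as two
- candidate steps: substrate <-> dormant form; substrate + partner -> target; substrate + target -> side product; partner + other conformer -> isomer of the product; substrate <-> other conformer
- in a conversion other conformer counts as not yet reacted

- all flasks from highest to lowest amount of target, in percent of the substrate and other conformer together charged, at 6.0 min (alpha / epsilon / delta / zeta / eta)
- the amount of target, in percent of the substrate and other conformer together charged of the flask you put first, at 6.0 min
- the amount of target, in percent of the substrate and other conformer together charged of the flask you put last, at 6.0 min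

65.2 % of the charge stands as target plus substrate at 12.0 s in Tuesday's run, close to the 66.7 % charged as substrate. That balance belongs to the first 12.0 s of one run and says nothing about 6.0 min, for substrate <-> other conformer stands among the candidate steps. As a first estimate, then, I take the two as separate accounts, an assumption and not a finding, and ask how much partner reaches the substrate. My reckoning starts from a plain assumption: each other conformer takes one partner first. With x_B and x_E the equivalents of partner and other conformer per substrate,

W = min(1, x_B − x_E) / (1 + x_E), taken as zero when negative.

Where x_B − x_E falls below one, partner is the limiting reagent. On epsilon's charge this comes to 89.3 %, and this partner allowance is the quantity to carry. But an allowance is not a yield. By 80.0 s, Tuesday's target plus substrate has fallen to 55.0 %, so the reading gives a kept fraction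

f = 55.0 % / 66.7 % = 0.825.

My estimates of target, as f·W, are then:

epsilon 73.7 %, alpha 55.0 %, zeta 41.2 %, eta 27.5 %, delta 0 %.

Two objections stand. First, f counts Tuesday's last 6.0 % of substrate as future target, and epsilon is 3.79 times as concentrated, which favours substrate + target. If none of that substrate arrived, epsilon would drop to 65.6 %, still first. Second, no reading shows the other conformer, so its priority is assumed. If delta's partner instead split in proportion to the charges, delta would reach 11.9 %, so I place delta between that and zero, and last.

The forecast gives epsilon > alpha > zeta > eta > delta, the same order as mine, but with 62 % at the top, below my figure, and 22 % at the bottom, above my range. For delta its ground reads “dilute, only one third substrate”.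

    substrate ⇌ dormant form (K = 28.0, k = 0.180 min⁻¹)
    substrate + partner → target (k = 21.0 M⁻¹ min⁻¹)
    substrate + target → side product (k = 0.990 M⁻¹ min⁻¹)
    partner + other conformer → isomer of the product (k = 110 M⁻¹ min⁻¹)
    substrate ⇌ other conformer (K = 0.190, k = 0.150 min⁻¹)

Epsilon gives 75.6 % and delta 5.80 %, in the order epsilon > alpha > zeta > eta > delta. Epsilon still holds 20.2 % of its own partner at 6.00 min. My f·W for epsilon stood 2 percentage points below that result. Now raise epsilon's other conformer to 0.200 equiv, with the rest held: W becomes 83.3 %, and f·W becomes 68.8 %. That flask stands at 69.0 %.

The runs come from a simulation with constants of no real substance; noise was put on by code.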